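**Retrosynthetic overview**
1. Target 26 ← desilylation and C5–O acylation (acid 23) of the bicyclic 1,5-diol 22.
2. Seven-membered ring (formed second): intramolecular aldol C1–C5 of a C1/C2 enediol, unmasked from an internal alkyne, onto the C5 aldehyde of 18.
3. γ-Lactone (formed first): C6–C7 Barbier allylation of (S)-glyceraldehyde acetonide 15, then O6→C12 lactonisation; the extra glyceraldehyde carbon is later excised to unveil the C5 aldehyde.
4. Chain: C9/C10 syn pair by allenylstannane addition to aldehyde 4; C2–C3 by acetylide opening of (R)-propylene oxide 6; C11–C13 from methyl acrylate 11.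
5. Stereocentres: C4 and C2' from the chiral pool, C9/C10 from enantiopure but-3-yn-2-ol, C6/C7 from glyceraldehyde control, C1/C5 in the aldol.

Assumption: atoms are numbered as a 4,5-seco-guaian-12,6-olide (ring C1, C5–C10; side chain C2–C4, C15; lactone C11–C13), and the carbocycle is taken to arise in nature by aldol addition of a C1/C2 enediol to a C5 aldehyde, the lactone by O6–C12 lactonisation.

**Step 1**
Reactants: 1 but-3-yn-2-ol (single enantiomer, whichever gives (3R,4R)-5 in step 3)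
Product: 2 but-3-yn-2-yl methanesulfonate
Conditions: MsCl, Et3N, CH2Cl2, 0 °C
Reagents that add atoms: methanesulfonyl chloride CS(=O)(=O)Cl
Why: O-sulfonylation of the secondary alcohol; the stereocentre is not touched.

**Step 2**
Reactants: 2 but-3-yn-2-yl methanesulfonate
Product: 3 tributyl(buta-1,2-dien-1-yl)stannane
Conditions: Bu3SnH, LiN(iPr)2, THF, 0 °C; CuBr·SMe2, −78 °C; then 2
Reagents that add atoms: tributyltin hydride CCCC[SnH](CCCC)CCCC
Why: anti SN2' displacement of the propargylic mesylate by the stannylcopper reagent (Marshall allenylstannane synthesis) transfers the carbinol configuration to the allene axis.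

**Step 3**
Reactants: 3 tributyl(buta-1,2-dien-1-yl)stannane, in the antipode that leads to (3R,4R)-5; 4 3-[(tert-butyldimethylsilyl)oxy]propanal
Product: 5 (3R,4R)-1-[(tert-butyldimethylsilyl)oxy]-4-methylhex-5-yn-3-ol
Conditions: BF3·OEt2, CH2Cl2, −78 °C
Reagents that add atoms: none
Why: BF3-promoted anti SE2' addition of the chiral allenylstannane through an open transition state (Marshall propargylation) sets C10 from the allene axis and gives the syn C9/C10 homopropargylic alcohol.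

**Step 4**
Reactants: 5 (3R,4R)-1-[(tert-butyldimethylsilyl)oxy]-4-methylhex-5-yn-3-ol; 6 (R)-2-methyloxirane
Product: 8 (2R,6R,7R)-2,7,9-tris[(tert-butyldimethylsilyl)oxy]-6-methylnon-4-yne, via dilithium diolate 7 (not isolated)
Conditions: n-BuLi (2.1 equiv), THF/DMPU, −78 °C → rt; then TBSOTf (2.5 equiv), 2,6-lutidine, −78 → 0 °C
Reagents that add atoms: tert-butyldimethylsilyl trifluoromethanesulfonate CC(C)(C)[Si](C)(C)OS(=O)(=O)C(F)(F)F
Why: the lithium acetylide opens the epoxide at its CH2 terminus (SN2, so C4 keeps the R configuration of 6), and both lithium alkoxides are silylated in the same flask.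

**Step 5**
Reactants: 8 (2R,6R,7R)-2,7,9-tris[(tert-butyldimethylsilyl)oxy]-6-methylnon-4-yne
Product: 9 (3R,4R,8R)-3,8-bis[(tert-butyldimethylsilyl)oxy]-4-methylnon-5-yn-1-ol
Conditions: HF·pyridine, pyridine, THF, 0 °C
Reagents that add atoms: none
Why: selective desilylation, because the primary TBS ether is cleaved much faster than the two secondary ones under buffered fluoride.

**Step 6**
Reactants: 9 (3R,4R,8R)-3,8-bis[(tert-butyldimethylsilyl)oxy]-4-methylnon-5-yn-1-ol
Product: 10 (3R,4R,8R)-3,8-bis[(tert-butyldimethylsilyl)oxy]-4-methylnon-5-ynal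
Conditions: Dess–Martin periodinane, NaHCO3, CH2Cl2, rt
Reagents that add atoms: none
Why: Dess–Martin oxidation under buffered neutral conditions gives the β-silyloxy aldehyde without elimination.

**Step 7**
Reactants: 10 (3R,4R,8R)-3,8-bis[(tert-butyldimethylsilyl)oxy]-4-methylnon-5-ynal; 11 methyl acrylate
Product: 12 methyl (5R,6R,10R)-5,10-bis[(tert-butyldimethylsilyl)oxy]-3-hydroxy-6-methyl-2-methylideneundec-7-ynoate (both C3 epimers)
Conditions: DABCO (1 equiv), dioxane/H2O (1:1), rt, 2–4 d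
Reagents that add atoms: none
Why: Morita–Baylis–Hillman reaction; the new carbinol centre is irrelevant because it becomes sp2 in step 8.

**Step 8**
Reactants: 12 methyl (5R,6R,10R)-5,10-bis[(tert-butyldimethylsilyl)oxy]-3-hydroxy-6-methyl-2-methylideneundec-7-ynoate
Product: 13 methyl (2Z,5R,6R,10R)-2-(bromomethyl)-5,10-bis[(tert-butyldimethylsilyl)oxy]-6-methylundec-2-en-7-ynoate
Conditions: NBS, Me2S, CH2Cl2, 0 °C → rt
Reagents that add atoms: N-bromosuccinimide O=C1CCC(=O)N1Br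
Why: Corey–Kim-type bromination of the allylic alcohol with allylic transposition (SN2') gives the thermodynamically preferred (Z)-2-(bromomethyl)enoate.

**Step 9**
Reactants: 14 5,6-O-isopropylidene-L-gulono-1,4-lactone
Product: 15 (S)-2,2-dimethyl-1,3-dioxolane-4-carbaldehyde
Conditions: NaIO4 (2 equiv), H2O, pH 5.5 (NaOH), rt
Reagents that add atoms: none
Why: double periodate glycol cleavage excises C1–C3 of the lactone and leaves its C5 stereocentre as L-glyceraldehyde acetonide.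

**Step 10**
Reactants: 13 methyl (2Z,5R,6R,10R)-2-(bromomethyl)-5,10-bis[(tert-butyldimethylsilyl)oxy]-6-methylundec-2-en-7-ynoate; 15 (S)-2,2-dimethyl-1,3-dioxolane-4-carbaldehyde
Product: 17 (4S,5R)-4-[(2R,3R,7R)-2,7-bis[(tert-butyldimethylsilyl)oxy]-3-methyloct-4-yn-1-yl]-5-[(4S)-2,2-dimethyl-1,3-dioxolan-4-yl]-3-methylideneoxolan-2-one, via hydroxy ester 16 (not isolated)
Conditions: In powder, THF/H2O (1:1), rt; then PPTS (cat.), toluene, 50 °C
Reagents that add atoms: none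
Why: indium-mediated Barbier allylation through a cyclic chair transition state gives the C6/C7-syn adduct with Felkin–Anh (anti) addition to the α-alkoxy aldehyde (C6 R, C7 S), and O6 then closes the cis-γ-lactone on the C12 ester.

**Step 11**
Reactants: 17 (4S,5R)-4-[(2R,3R,7R)-2,7-bis[(tert-butyldimethylsilyl)oxy]-3-methyloct-4-yn-1-yl]-5-[(4S)-2,2-dimethyl-1,3-dioxolan-4-yl]-3-methylideneoxolan-2-one
Product: 18 (2R,3S)-3-[(2R,3R,7R)-2,7-bis[(tert-butyldimethylsilyl)oxy]-3-methyloct-4-yn-1-yl]-4-methylidene-5-oxooxolane-2-carbaldehyde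
Conditions: H5IO6, EtOAc, rt; used crude
Reagents that add atoms: none
Why: periodic acid hydrolyses the terminal acetonide and cleaves the resulting glycol in one operation, unveiling the C5 aldehyde without touching C6.

**Step 12**
Reactants: 18 (2R,3S)-3-[(2R,3R,7R)-2,7-bis[(tert-butyldimethylsilyl)oxy]-3-methyloct-4-yn-1-yl]-4-methylidene-5-oxooxolane-2-carbaldehyde
Product: 22 (3aS,5R,6S,7S,8S,8aR)-5-[(tert-butyldimethylsilyl)oxy]-7-[(3R)-3-[(tert-butyldimethylsilyl)oxy]butanoyl]-7,8-dihydroxy-6-methyl-3-methylideneoctahydro-2H-cyclohepta[b]furan-2-one, via bis(boryl)alkene 19 (not isolated), via boron enediolate 20 (not isolated), via bis(borate) aldolate 21 (not isolated)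
Conditions: Pt(dba)2 (3 mol %), PCy3 (3 mol %), B2pin2 (1.1 equiv), toluene, rt; then Me3NO (2.2 equiv), CH2Cl2, 0 °C; then BF3·OEt2 (4 equiv), −78 → −40 °C; pH 7 buffer
Reagents that add atoms: bis(pinacolato)diboron CC1(C)OB(OC1(C)C)B1OC(C)(C)C(C)(C)O1; trimethylamine N-oxide C[N+](C)(C)[O-]
Why: Proposed new method: cis-diboration of the alkyne (zerovalent platinum, Miyaura-type) followed by C–B oxidation with Me3NO unmasks the C1/C2 enediol as its bis(pinacol borate) without base, and this enol borate adds through C1 (seven- rather than eight-membered ring) to the BF3-activated C5 aldehyde in a 7-enolexo Mukaiyama-type aldol (closest known: aldol additions of enol borates made by amine-oxide oxidation of alkenylboronates, and Mukaiyama aldols of 1,2-bis(silyloxy)alkenes); C1 is set by A(1,3) strain (C10–H in the enediol plane, tether on the face opposite the C10 methyl) and C5 by an open chair-like transition state in which the BF3-bound C5=O lies anti to the C1–O and C6–O bonds, giving the 1,5-trans diol.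

**Step 13**
Reactants: 22 the diol of step 12; 23 (R)-2-methylbutanoic acid
Product: 25 (3aS,5R,6S,7S,8S,8aR)-5-[(tert-butyldimethylsilyl)oxy]-7-[(3R)-3-[(tert-butyldimethylsilyl)oxy]butanoyl]-7-hydroxy-6-methyl-3-methylidene-2-oxooctahydro-2H-cyclohepta[b]furan-8-yl (2R)-2-methylbutanoate, via mixed anhydride 24 (not isolated)
Conditions: 2,4,6-Cl3C6H2COCl, Et3N, THF, rt; then 22, DMAP, toluene, 0 °C → rt
Reagents that add atoms: none
Why: Yamaguchi esterification acylates only the secondary C5–OH (the tertiary C1–OH is inert, C4 and C9 are silylated) and keeps the α-stereocentre of the acid.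

**Step 14**
Reactants: 25 the bis-silyl ester of step 13
Product: 26 (3aS,5R,6S,7S,8S,8aR)-5,7-dihydroxy-7-[(3R)-3-hydroxybutanoyl]-6-methyl-3-methylidene-2-oxooctahydro-2H-cyclohepta[b]furan-8-yl (2R)-2-methylbutanoate
Conditions: HF·pyridine, THF, 0 °C → rt
Reagents that add atoms: none
Why: fluoride desilylation of the two secondary TBS ethers under mildly acidic conditions that spare the lactone, the ester and the β-hydroxy ketone.

**Compound list**
1 | but-3-yn-2-ol (one enantiomer; the SMILES omit the configuration of 1–3) | CC(O)C#C | starting material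
2 | but-3-yn-2-yl methanesulfonate | CC(OS(C)(=O)=O)C#C | intermediate
3 | tributyl(buta-1,2-dien-1-yl)stannane (axially chiral allene) | CC([H])=C=C([H])[Sn](CCCC)(CCCC)CCCC | intermediate
4 | 3-[(tert-butyldimethylsilyl)oxy]propanal | O=CCCO[Si](C)(C)C(C)(C)C | starting material
5 | (3R,4R)-1-[(tert-butyldimethylsilyl)oxy]-4-methylhex-5-yn-3-ol | CC(C)(C)[Si](C)(C)OCC[C@@H](O)[C@H](C)C#C | intermediate
6 | (R)-2-methyloxirane | C[C@@H]1CO1 | starting material
7 | dilithium (2R,6R,7R)-9-[(tert-butyldimethylsilyl)oxy]-6-methylnon-4-yne-2,7-diolate | [Li+].[Li+].CC(C)(C)[Si](C)(C)OCC[C@@H]([O-])[C@H](C)C#CC[C@@H](C)[O-] | intermediate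
8 | (2R,6R,7R)-2,7,9-tris[(tert-butyldimethylsilyl)oxy]-6-methylnon-4-yne | CC(C)(C)[Si](C)(C)OCC[C@@H](O[Si](C)(C)C(C)(C)C)[C@H](C)C#CC[C@@H](C)O[Si](C)(C)C(C)(C)C | intermediate
9 | (3R,4R,8R)-3,8-bis[(tert-butyldimethylsilyl)oxy]-4-methylnon-5-yn-1-ol | OCC[C@@H](O[Si](C)(C)C(C)(C)C)[C@H](C)C#CC[C@@H](C)O[Si](C)(C)C(C)(C)C | intermediate
10 | (3R,4R,8R)-3,8-bis[(tert-butyldimethylsilyl)oxy]-4-methylnon-5-ynal | O=CC[C@@H](O[Si](C)(C)C(C)(C)C)[C@H](C)C#CC[C@@H](C)O[Si](C)(C)C(C)(C)C | intermediate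
11 | methyl acrylate | C=CC(=O)OC | starting material
12 | methyl (5R,6R,10R)-5,10-bis[(tert-butyldimethylsilyl)oxy]-3-hydroxy-6-methyl-2-methylideneundec-7-ynoate (C3 epimers) | C=C(C(=O)OC)C(O)C[C@@H](O[Si](C)(C)C(C)(C)C)[C@H](C)C#CC[C@@H](C)O[Si](C)(C)C(C)(C)C | intermediate
13 | methyl (2Z,5R,6R,10R)-2-(bromomethyl)-5,10-bis[(tert-butyldimethylsilyl)oxy]-6-methylundec-2-en-7-ynoate | COC(=O)/C(CBr)=C/C[C@@H](O[Si](C)(C)C(C)(C)C)[C@H](C)C#CC[C@@H](C)O[Si](C)(C)C(C)(C)C | intermediate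
14 | 5,6-O-isopropylidene-L-gulono-1,4-lactone | O=C1O[C@H]([C@@H]2COC(C)(C)O2)[C@H](O)[C@@H]1O | starting material
15 | (S)-2,2-dimethyl-1,3-dioxolane-4-carbaldehyde | O=C[C@@H]1COC(C)(C)O1 | intermediate
16 | methyl (3S,5R,6R,10R)-5,10-bis[(tert-butyldimethylsilyl)oxy]-3-[(R)-[(4S)-2,2-dimethyl-1,3-dioxolan-4-yl](hydroxy)methyl]-6-methyl-2-methylideneundec-7-ynoate | C=C(C(=O)OC)[C@@H]([C@@H](O)[C@@H]1COC(C)(C)O1)C[C@@H](O[Si](C)(C)C(C)(C)C)[C@H](C)C#CC[C@@H](C)O[Si](C)(C)C(C)(C)C | intermediate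
17 | (4S,5R)-4-[(2R,3R,7R)-2,7-bis[(tert-butyldimethylsilyl)oxy]-3-methyloct-4-yn-1-yl]-5-[(4S)-2,2-dimethyl-1,3-dioxolan-4-yl]-3-methylideneoxolan-2-one | C=C1C(=O)O[C@@H]([C@@H]2COC(C)(C)O2)[C@H]1C[C@@H](O[Si](C)(C)C(C)(C)C)[C@H](C)C#CC[C@@H](C)O[Si](C)(C)C(C)(C)C | intermediate
18 | (2R,3S)-3-[(2R,3R,7R)-2,7-bis[(tert-butyldimethylsilyl)oxy]-3-methyloct-4-yn-1-yl]-4-methylidene-5-oxooxolane-2-carbaldehyde | C=C1C(=O)O[C@@H](C=O)[C@H]1C[C@@H](O[Si](C)(C)C(C)(C)C)[C@H](C)C#CC[C@@H](C)O[Si](C)(C)C(C)(C)C | intermediate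
19 | (Z)-C1,C2-bis(pinacolboryl)alkene derived from 18 (cis-diborylated alkyne) | C=C1C(=O)O[C@@H](C=O)[C@H]1C[C@@H](O[Si](C)(C)C(C)(C)C)[C@H](C)/C(B2OC(C)(C)C(C)(C)O2)=C(B3OC(C)(C)C(C)(C)O3)\C[C@@H](C)O[Si](C)(C)C(C)(C)C | intermediate
20 | (Z)-C1,C2-enediol bis(pinacol borate) derived from 18 | C=C1C(=O)O[C@@H](C=O)[C@H]1C[C@@H](O[Si](C)(C)C(C)(C)C)[C@H](C)/C(OB2OC(C)(C)C(C)(C)O2)=C(OB3OC(C)(C)C(C)(C)O3)\C[C@@H](C)O[Si](C)(C)C(C)(C)C | intermediate
21 | O1,O5-bis(pinacolboryl) derivative of diol 22 | C=C1C(=O)O[C@@H]2[C@H]1C[C@@H](O[Si](C)(C)C(C)(C)C)[C@H](C)[C@@](OB3OC(C)(C)C(C)(C)O3)(C(=O)C[C@@H](C)O[Si](C)(C)C(C)(C)C)[C@H]2OB4OC(C)(C)C(C)(C)O4 | intermediate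
22 | (3aS,5R,6S,7S,8S,8aR)-5-[(tert-butyldimethylsilyl)oxy]-7-[(3R)-3-[(tert-butyldimethylsilyl)oxy]butanoyl]-7,8-dihydroxy-6-methyl-3-methylideneoctahydro-2H-cyclohepta[b]furan-2-one | C=C1C(=O)O[C@@H]2[C@H]1C[C@@H](O[Si](C)(C)C(C)(C)C)[C@H](C)[C@@](O)(C(=O)C[C@@H](C)O[Si](C)(C)C(C)(C)C)[C@H]2O | intermediate
23 | (R)-2-methylbutanoic acid | CC[C@@H](C)C(=O)O | starting material
24 | (2R)-2-methylbutanoic 2,4,6-trichlorobenzoic anhydride | CC[C@@H](C)C(=O)OC(=O)c1c(Cl)cc(Cl)cc1Cl | intermediate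
25 | (3aS,5R,6S,7S,8S,8aR)-5-[(tert-butyldimethylsilyl)oxy]-7-[(3R)-3-[(tert-butyldimethylsilyl)oxy]butanoyl]-7-hydroxy-6-methyl-3-methylidene-2-oxooctahydro-2H-cyclohepta[b]furan-8-yl (2R)-2-methylbutanoate | C=C1C(=O)O[C@@H]2[C@H]1C[C@@H](O[Si](C)(C)C(C)(C)C)[C@H](C)[C@@](O)(C(=O)C[C@@H](C)O[Si](C)(C)C(C)(C)C)[C@H]2OC(=O)[C@H](C)CC | intermediate
26 | (3aS,5R,6S,7S,8S,8aR)-5,7-dihydroxy-7-[(3R)-3-hydroxybutanoyl]-6-methyl-3-methylidene-2-oxooctahydro-2H-cyclohepta[b]furan-8-yl (2R)-2-methylbutanoate | C=C1C(=O)O[C@@H]2[C@H]1C[C@@H](O)[C@H](C)[C@@](O)(C(=O)C[C@@H](C)O)[C@H]2OC(=O)[C@H](C)CC | target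

**Step count**
Total steps: 14. Longest linear sequence: 13 (steps 1–8 and 10–14, from 1).

**Three steps most likely to fail**

Step 12 (diboration, enediol unmasking and ring-closing aldol). The diboration must be selective for the alkyne over the aldehyde and the α-methylene lactone, the enol borate must be nucleophilic enough under BF3, and the C5 configuration rests on an open transition state. A boron-bridged closed transition state of the (Z)-enediolate would instead favour the 1,5-cis diol. The fallback uses exactly that outcome and sets C5 together with the ester by substitution. It sets out from 20 and comes back at 25. Enediolate 20 is warmed to 40 °C without BF3 and hydrolysed to give the C5 epimer of 22, the 1,5-cis diol F5. SO2Cl2 and Et3N at −40 °C close the cyclic sulfate F6. Cesium (R)-2-methylbutanoate (from 23 and Cs2CO3) in DMF opens it at the secondary C5 with inversion to the C1 hydrogen sulfate F7. Catalytic H2SO4 in wet THF hydrolyses F7 to 25.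

Step 3 (syn-selective allenylstannane addition). With an unbranched aldehyde the syn:anti ratio may be modest. The fallback sets out from 4 and comes back at 5. Purchased (S)-but-3-yn-2-ol is mesylated to (S)-but-3-yn-2-yl methanesulfonate F1. Pd(dppf)Cl2 and InI in THF/HMPA (allenylindium formed through zerovalent palladium, cyclic transition state, net inversion at C10) add it to 4 to give the anti alcohol (3S,4R)-1-[(tert-butyldimethylsilyl)oxy]-4-methylhex-5-yn-3-ol F2. Mitsunobu inversion at C9 with 4-nitrobenzoic acid, PPh3 and DIAD gives (3R,4R)-1-[(tert-butyldimethylsilyl)oxy]-4-methylhex-5-yn-3-yl 4-nitrobenzoate F3. K2CO3 in MeOH then returns 5.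

Step 10 (Barbier allylation and lactonisation). The syn and Felkin selectivities depend on an equilibrating allylindium species. The fallback sets out from 13 and comes back at 17. Pd2(dba)3-catalysed borylation of 13 with B2pin2 gives the geometrically defined allylboronate methyl (2E,5R,6R,10R)-5,10-bis[(tert-butyldimethylsilyl)oxy]-6-methyl-2-[(4,4,5,5-tetramethyl-1,3,2-dioxaborolan-2-yl)methyl]undec-2-en-7-ynoate F4. Its allylboration of 15 (toluene, 80 °C, or Sc(OTf)3 catalysis) runs through a closed chair transition state, so the alkene geometry is translated stereospecifically into the C6/C7-syn adduct with Felkin control, and PPTS then lactonises to 17.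

**Further compounds**
F1 | step 3 | (S)-but-3-yn-2-yl methanesulfonate | C[C@H](OS(C)(=O)=O)C#C
F2 | step 3 | (3S,4R)-1-[(tert-butyldimethylsilyl)oxy]-4-methylhex-5-yn-3-ol | CC(C)(C)[Si](C)(C)OCC[C@H](O)[C@H](C)C#C
F3 | step 3 | (3R,4R)-1-[(tert-butyldimethylsilyl)oxy]-4-methylhex-5-yn-3-yl 4-nitrobenzoate | CC(C)(C)[Si](C)(C)OCC[C@@H](OC(=O)c1ccc(cc1)[N+](=O)[O-])[C@H](C)C#C
F4 | step 10 | methyl (2E,5R,6R,10R)-5,10-bis[(tert-butyldimethylsilyl)oxy]-6-methyl-2-[(4,4,5,5-tetramethyl-1,3,2-dioxaborolan-2-yl)methyl]undec-2-en-7-ynoate | COC(=O)/C(CB1OC(C)(C)C(C)(C)O1)=C/C[C@@H](O[Si](C)(C)C(C)(C)C)[C@H](C)C#CC[C@@H](C)O[Si](C)(C)C(C)(C)C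
F5 | step 12 | (3aS,5R,6S,7S,8R,8aR)-5-[(tert-butyldimethylsilyl)oxy]-7-[(3R)-3-[(tert-butyldimethylsilyl)oxy]butanoyl]-7,8-dihydroxy-6-methyl-3-methylideneoctahydro-2H-cyclohepta[b]furan-2-one (C5 epimer of 22) | C=C1C(=O)O[C@@H]2[C@H]1C[C@@H](O[Si](C)(C)C(C)(C)C)[C@H](C)[C@@](O)(C(=O)C[C@@H](C)O[Si](C)(C)C(C)(C)C)[C@@H]2O
F6 | step 12 | 7,8-cyclic sulfate of F5 | C=C1C(=O)O[C@@H]2[C@H]1C[C@@H](O[Si](C)(C)C(C)(C)C)[C@H](C)[C@@]3(OS(=O)(=O)O[C@H]23)C(=O)C[C@@H](C)O[Si](C)(C)C(C)(C)C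
F7 | step 12 | C1 (ring position 7) hydrogen sulfate of ester 25 | C=C1C(=O)O[C@@H]2[C@H]1C[C@@H](O[Si](C)(C)C(C)(C)C)[C@H](C)[C@@](OS(=O)(=O)O)(C(=O)C[C@@H](C)O[Si](C)(C)C(C)(C)C)[C@H]2OC(=O)[C@H](C)CC
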